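# Kweichowenol B by an α-benzoyloxyacrolein Diels–Alder route

Atom numbering used throughout: C1 is the quaternary carbinol carbon, C2 and C3 are the CHOH carbons, C4 is the CHOBz carbon, C5=C6 is the ring alkene and C7 is the exocyclic CH2. O1–O4 and O7 are the oxygens on those carbons. The ring face that carries the C1 hydroxyl is called the lower face.

## The problem

Kweichowenol B (15) is a monocyclic cyclohexene: C1 is a quaternary carbinol carrying the benzoyloxymethyl carbon C7, C2 and C3 are secondary carbinols, C4 bears an allylic benzoate, and C5=C6 closes the ring back to C1. The four contiguous stereocentres alternate, so that with O1 on the lower face O2 is up (cis to C7), O3 is down and the C4 benzoate is up, and every pair of neighbouring C–O bonds is trans. C1 cannot be corrected once made and nothing in the ring can direct its formation, so it has to come from a reagent-controlled reaction; C2 can be set together with it, the C2 oxygen can then send an oxidant to the opposite face of C3=C4, and C4 follows from C3 by inversion at the allylic end of a vinyl oxirane. The two benzoates must end on O7 and O4 only, although benzoates next to free hydroxyls migrate under base (O4 to O3, O7 to O1). The C4 benzoate is allylic and would ionise under strong acid or with zerovalent palladium, and the cyclohexadiene intermediates can aromatise by losing the C1 oxygen together with the C2 hydrogen. The enabling feature is that C1 carries an oxygen and the one-carbon unit C7 and lies between C6 and the oxygenated C2, so that C6–C1(O)–C7 is the skeleton of an α-acyloxyacrolein and C2–C5 that of a 1-oxygenated butadiene. A [4+2] cycloaddition forming C1–C2 and C5–C6 therefore sets C1 and C2 in one step. The price is that the cycloaddition leaves the alkene at C3=C4 whereas the target has it at C5=C6, so the unsaturation must be moved while C3 and C4 are oxygenated.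

## Retrosynthesis

**15 ⇒ 14.** Only protecting groups are removed: the O1–Si bond of a triethylsilyl ether and the O2–acyl bond of an acetate, leading back to 14. Ending on a deprotection is preferred to ending on a benzoylation, because picking O4 among the hydroxyls of a polyol is far less certain than unmasking O1 and O2 with both benzoates already placed. Both groups fall in acidic methanol, where benzoates exchange slowly and do not migrate. The forward step must cleave a hindered secondary acetate without touching a neopentyl-type primary benzoate or an allylic one.

**14 ⇒ 13.** The C4–O bond of the benzoate is cut to reveal vinyl oxirane 13, with the oxirane on C3–C4 opposite the C2 acetate and C5=C6 in place. This cut places the acyl group and sets the trans C3/C4 relationship in one event, whereas a 3,4-diol followed by selective acylation would need two secondary hydroxyls to be told apart. The forward reaction is an SN2 opening by a carboxylate at the allylic carbon with inversion. It must prefer C4 over the non-allylic C3, must not run as conjugate attack at C6, and must not let the C2 acetate open the oxirane from within.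

**13 ⇒ 12.** The two C–O bonds of the oxirane are removed to give cyclohexadiene 12, which holds only the two stereocentres of the cycloadduct. Epoxidising before C5=C6 exists would be safer facially but would leave no handle for introducing that alkene afterwards. The forward step must choose C3=C4 over C5=C6 and the face anti to the C2 acetate. For this reason C1 carries a bulky silyl ether that cannot donate a hydrogen bond.

**12 ⇒ 9.** The C5=C6 π bond is removed, giving cyclohexene 9 by way of the allylic bromides 10 and 11. Radical bromination and dehydrobromination is preferred to a stepwise oxygen-based transposition because both regioisomeric bromides converge on the same diene. An acetate at C2 also deactivates the one competing allylic hydrogen, which a silyl ether would not. The forward reaction must abstract hydrogen at C5 and eliminate toward C6.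

**9 ⇒ 8 ⇒ 6.** Removing the silyl group gives carbinol 8. Returning the benzoyl group from O7 to O1 (compound 7) and re-oxidising C7 leads to aldehyde 6. The benzoate that the target needs on O7 is thus carried by the dienophile from the start and is relayed, not installed separately. The forward sequence requires the benzoyl group, not the acetyl group, to move to O7.

**6 ⇒ 4 + 5.** C1–C2 and C5–C6 are cut in a retro-[4+2] to 2-(benzoyloxy)acrolein 4 and (E)-1-acetoxybutadiene 5. Other pairs of ring bonds would not place the acrolein α-carbon at C1, and only this pair makes the quaternary centre and its neighbour together from two achiral pieces of three and four carbons. The forward reaction must give ortho regiochemistry, endo orientation of the formyl group and one enantiomer. An enol acetate is chosen for 5 because it tolerates an acidic ammonium catalyst.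

**4 ⇒ 3 ⇒ 1 + 2.** Read backwards, acrolein 4 and acetone recombine in a hetero-[4+2] sense to the dioxin enol ester 3. Cutting its O–acyl bond leads to commercial ketone 1 and benzoyl chloride 2. The unstable acrolein is thereby stored as a stable precursor and released just before use; the forward cycloreversion only has to be driven by removal of acetone.

## Roads not taken

Alternative 1: The cut is at the C1–O and C2–O bonds and takes the ring back to benzoic acid A1, whose carboxyl carbon becomes C7. In the forward direction a benzoate dioxygenase, in whole cells of a mutant lacking the diol dehydrogenase, adds two oxygens across the ipso and ortho carbons and gives diol acid A2 in one step. A2 is enantiopure, has C1 in the configuration of 15 and already contains the C3–C6 diene. In step economy this is clearly better than the chosen plan up to the diene stage, since A2 corresponds to 12, which here takes six steps. Its weak points are these: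
- A2 is a cis-diol, whereas 15 has O1 and O2 trans. C2 would have to be inverted at a carbinol that is allylic to a diene and next to a quaternary centre, where displacement competes with allylic transposition and aromatisation.
- The carboxyl group of the acid-sensitive A2 must be reduced to the C7 alcohol.
- The key step is a fermentation with a particular strain and gives one enantiomeric series only.

Against the shorter sequence, the chosen plan sets C7 cis to O2 directly through the endo transition state, needs no inversion, and uses shelf reagents with either catalyst antipode.

Alternative 2: The cut is at C2–O and C3–O, read as an oxirane, on the achiral dienone A3, a 4-hydroxycyclohexa-2,5-dienone that already carries the C7 benzoate. In the forward direction a chiral primary-amine salt with aqueous H2O2 would epoxidise one of the two enantiotopic enone alkenes on the hydroxyl face, giving A4 and fixing C1, C2 and C3 together. A3 is achiral and should be reachable in very few steps by oxidative dearomatisation, and C5=C6 and the C4 oxygen are present from the start. Nothing like steps 6 and 7 of the chosen route is needed, which is a real advantage at the chosen plan's least secure stage. Its weak points are these: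
- In A4 the oxirane oxygen is syn to O1, which is right for C3 but wrong for C2. C2 must be inverted by opening the oxirane at the neopentyl-like C2, while the carbonyl activates C3.
- The C4 carbonyl of the base-sensitive A4 must be reduced trans to O3 and the resulting hydroxyl benzoylated selectively.

On paper this route is shorter. The chosen plan has C2 correct from the cycloaddition, and its oxirane 13 is biased electronically toward the right carbon, C4, whereas in A4 the bias runs the wrong way.

Alternative 3: The cut is at C3–C4 and C5–C6. Furan-3-ylmethyl benzoate A5 supplies C6, C1, C2, C3, C7 and a bridging oxygen, and 2-bromoacrolein A6 supplies C4 and C5. In the forward direction a Diels–Alder reaction under a chiral boron Lewis acid gives oxabicycle A7, a cycloaddition of a well-precedented type. After oxidative excision of the bromo-formyl unit to leave a carbonyl at C4, base would open the oxygen bridge by β-elimination, creating C5=C6 by a polar, regiospecific process and leaving the bridge oxygen on C3. That is cleaner than the radical bromination of step 6. Its weak points are these: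
- In A7 C1 is still an alkene carbon. The quaternary carbinol, the hardest centre, is not made by the key step and must come from a later face-selective oxidation of C1=C2 with a trans outcome.
- The formyl carbon is surplus and has to be excised.
- Only C3 of the stereocentres of A7 survives.
- A5 can add in two orientations, and cycloadducts of the A7 type revert readily.

This route is longer and leaves the main problem open, whereas the chosen plan spends its key step on C1 and C2.

Key step: step 3

## Route

Assumption: the (S)-diamine is written as the antipode that leads to (1S,2S)-6. This sense of induction is extrapolated from cyclic dienes and must be confirmed by correlation, and the (R)-diamine is used instead if it proves opposite.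

Assumption: commercial 1-acetoxybuta-1,3-diene is an E/Z mixture in which only the E isomer 5 is a competent diene. It is used in excess without separation.

Step 1
Reactants: 1 2,2-dimethyl-1,3-dioxan-5-one; 2 benzoyl chloride
Product: 3 2,2-dimethyl-4H-1,3-dioxin-5-yl benzoate
Conditions: Et3N, DMAP (cat.), CH2Cl2, 0 °C to rt
Reagents that add atoms: none
Why: O-Acylation of a ketone enolate (enol ester formation): the α,α'-dialkoxy ketone is acidic enough for Et3N, and the acylpyridinium ion formed with DMAP is trapped on oxygen to give the dioxin enol benzoate; no stereocentre is formed.

Step 2
Reactants: 3 2,2-dimethyl-4H-1,3-dioxin-5-yl benzoate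
Product: 4 2-(benzoyloxy)prop-2-enal
Conditions: toluene, 110 °C, slow N2 stream
Reagents that add atoms: none
Why: Retro-hetero-Diels–Alder cycloreversion of the 4H-1,3-dioxin: heating splits the ring into the enal and acetone, whose removal in the gas stream drives the reaction; 4 is used at once because 2-acyloxyacroleins polymerise on storage.

Step 3
Reactants: 4 2-(benzoyloxy)prop-2-enal; 5 (E)-buta-1,3-dien-1-yl acetate
Product: 6 (1S,2S)-2-acetoxy-1-formylcyclohex-3-en-1-yl benzoate (formyl cis to acetoxy)
Conditions: (S)-1,1'-binaphthyl-2,2'-diamine (10 mol%), HNTf2 (19 mol%), EtCN, −75 to −40 °C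
Reagents that add atoms: none
Why: One amino group of the diammonium salt condenses with the aldehyde of 4 to an iminium ion, the LUMO-lowered dienophile, while the second ammonium group can hydrogen-bond to the benzoate carbonyl and hold the ion in one conformation. Diene 5 adds in a concerted, asynchronous [4+2] cycloaddition in which its unsubstituted terminus C5 bonds first to the iminium β-carbon C6 and its acetoxy terminus C2 then closes onto C1; hydrolysis of the product iminium returns the catalyst. The six-membered carbocycle is thus closed by an intermolecular suprafacial–suprafacial cycloaddition that forms C5–C6 and C1–C2 in the same step. The closest known reactions are the diammonium-salt-catalysed Diels–Alder additions of α-acyloxyacroleins to cyclic and simple acyclic dienes and the iminium-catalysed additions of 1-acetoxybutadiene to enals. C1 is set by the catalyst, whose binaphthyl backbone covers one face of the iminium ion; C2 follows from the E geometry of 5 and an endo arrangement of the C=N unit, which puts the formyl carbon cis to the acetoxy group. The step needs ortho regiochemistry, endo selectivity and one iminium face: the first is secured by the acetoxy donor, which makes C5 the nucleophilic terminus and matches it with the electrophilic β-carbon, the second by secondary overlap that no bridging methylene opposes in an open-chain diene, and the third by the catalyst. An enol acetate is chosen as the diene because, unlike a silyl dienol ether, it survives the acidic ammonium salt.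

Step 4
Reactants: 6 (1S,2S)-2-acetoxy-1-formylcyclohex-3-en-1-yl benzoate
Product: 8 [(1R,2S)-2-acetoxy-1-hydroxycyclohex-3-en-1-yl]methyl benzoate, via tertiary benzoate carbinol 7 (not isolated)
Conditions: NaBH4, MeOH/THF, −40 to 0 °C; AcOH quench once the shift is complete
Reagents that add atoms: none
Why: Borohydride reduces the aldehyde and leaves the esters; the primary alkoxide of 7 adds to the neighbouring tertiary benzoate through a five-membered orthoester anion that collapses with the acyl group on the less hindered primary oxygen (1,2 O-to-O acyl migration, downhill from a tertiary to a primary ester). The acetate could be reached only through a six-membered intermediate, and an acidic quench applied as soon as the shift is complete stops further equilibration; C1 and C2 are not touched.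

Step 5
Reactants: 8 [(1R,2S)-2-acetoxy-1-hydroxycyclohex-3-en-1-yl]methyl benzoate
Product: 9 [(1R,2S)-2-acetoxy-1-(triethylsilyloxy)cyclohex-3-en-1-yl]methyl benzoate
Conditions: TESOTf, 2,6-lutidine, CH2Cl2, −40 to 0 °C
Reagents that add atoms: triethylsilyl trifluoromethanesulfonate, CC[Si](CC)(CC)OS(=O)(=O)C(F)(F)F
Why: Silylation of a tertiary alcohol with a silyl triflate and a hindered pyridine base; the ether removes the hydrogen-bond donor that would steer an oxidant to C5=C6 in step 7, adds bulk on the C6 side, and later falls under the same acidic conditions as the acetate.

Step 6
Reactants: 9 [(1R,2S)-2-acetoxy-1-(triethylsilyloxy)cyclohex-3-en-1-yl]methyl benzoate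
Product: 12 [(1R,6S)-6-acetoxy-1-(triethylsilyloxy)cyclohexa-2,4-dien-1-yl]methyl benzoate, via allylic 5-bromide 10 (not isolated), via transposed allylic 3-bromide 11 (not isolated)
Conditions: NBS, AIBN (cat.), PhCF3, 80 °C; filter, concentrate; DBU, THF, 0 °C to rt
Reagents that add atoms: none
Why: Wohl–Ziegler bromination followed by dehydrobromination: the bromine atom abstracts a C5 hydrogen, the only allylic methylene (the C2 hydrogen is deactivated toward this electrophilic radical by the acetoxy group), and the allyl radical is captured at C5 (10) or C3 (11). DBU removes HBr from 10 by 1,2-elimination toward C6 and from 11 by 1,4-elimination, so both converge on diene 12; C1 is quaternary, so loss of HBr cannot continue to an arene, and the stereocentres are untouched.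

Step 7
Reactants: 12 [(1R,6S)-6-acetoxy-1-(triethylsilyloxy)cyclohexa-2,4-dien-1-yl]methyl benzoate
Product: 13 [(1R,2S,3R,6R)-2-acetoxy-3-(triethylsilyloxy)-7-oxabicyclo[4.1.0]hept-4-en-3-yl]methyl benzoate (C3–C4 oxirane trans to the C2 acetate; C5=C6 retained)
Conditions: dimethyldioxirane (1 equiv), acetone/CH2Cl2, −20 °C
Reagents that add atoms: dimethyldioxirane, CC1(C)OO1
Why: Electrophilic epoxidation of a 1,3-diene by a dioxirane under neutral conditions: C3=C4 is preferred because C5=C6 is flanked by the fully substituted C1, whose silyloxy and benzoyloxymethyl groups cover both of its faces, and the oxidant approaches C3=C4 anti to the pseudoaxial C2 acetate, setting C3 and C4 with both C–O bonds on the lower face. The remaining alkene of 13 is deactivated by the allylic oxirane, which limits over-oxidation, and the acid-free medium preserves the vinyl oxirane.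

Step 8
Reactants: 13 [(1R,2S,3R,6R)-2-acetoxy-3-(triethylsilyloxy)-7-oxabicyclo[4.1.0]hept-4-en-3-yl]methyl benzoate
Product: 14 [(1R,4S,5R,6S)-6-acetoxy-4-(benzoyloxy)-5-hydroxy-1-(triethylsilyloxy)cyclohex-2-en-1-yl]methyl benzoate
Conditions: PhCO2H (4 equiv), Et3N (1 equiv), toluene, rt to 40 °C
Reagents that add atoms: benzoic acid, O=C(O)c1ccccc1
Why: Opening of a vinyl oxirane by a carboxylic acid/carboxylate pair: hydrogen bonding from the acid activates the oxirane and benzoate attacks the allylic carbon C4 in an SN2 manner with inversion, giving the trans C3-hydroxy C4-benzoate; C3 is non-allylic and next to the acetoxy-bearing C2, and conjugate attack at C6 is blocked by the quaternary C1. C4 is set by inversion and C3 keeps its oxygen; a shift of the acetyl group from O2 to O3 here would be without consequence, since step 9 removes it from either position.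

Step 9
Reactants: 14 [(1R,4S,5R,6S)-6-acetoxy-4-(benzoyloxy)-5-hydroxy-1-(triethylsilyloxy)cyclohex-2-en-1-yl]methyl benzoate
Product: 15 kweichowenol B, [(1R,4S,5S,6S)-4-(benzoyloxy)-1,5,6-trihydroxycyclohex-2-en-1-yl]methyl benzoate
Conditions: HCl (1.25 M in MeOH), CH2Cl2/MeOH, 0 °C to rt
Reagents that add atoms: none
Why: Acid-catalysed methanolysis: the tertiary silyl ether is solvolysed quickly and the acetate is transesterified much faster than the benzoates, a selectivity routinely used to remove acetyl in the presence of benzoyl groups; the non-basic medium avoids the alkoxide-driven benzoyl shifts from O4 to O3 and from O7 to O1, and no stereocentre is affected.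

## Compound list

1 | 2,2-dimethyl-1,3-dioxan-5-one | CC1(C)OCC(=O)CO1 | starting material
2 | benzoyl chloride | O=C(Cl)c1ccccc1 | starting material
3 | 2,2-dimethyl-4H-1,3-dioxin-5-yl benzoate | CC1(C)OCC(OC(=O)c2ccccc2)=CO1 | intermediate
4 | 2-(benzoyloxy)prop-2-enal | C=C(OC(=O)c1ccccc1)C=O | intermediate
5 | (E)-buta-1,3-dien-1-yl acetate | CC(=O)O/C=C/C=C | starting material
6 | (1S,2S)-2-acetoxy-1-formylcyclohex-3-en-1-yl benzoate | O=C[C@]1(OC(=O)c2ccccc2)CCC=C[C@@H]1OC(C)=O | intermediate
7 | (1R,2S)-2-acetoxy-1-(hydroxymethyl)cyclohex-3-en-1-yl benzoate (not isolated) | OC[C@]1(OC(=O)c2ccccc2)CCC=C[C@@H]1OC(C)=O | intermediate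
8 | [(1R,2S)-2-acetoxy-1-hydroxycyclohex-3-en-1-yl]methyl benzoate | O=C(OC[C@]1(O)CCC=C[C@@H]1OC(C)=O)c1ccccc1 | intermediate
9 | [(1R,2S)-2-acetoxy-1-(triethylsilyloxy)cyclohex-3-en-1-yl]methyl benzoate | O=C(OC[C@]1(O[Si](CC)(CC)CC)CCC=C[C@@H]1OC(C)=O)c1ccccc1 | intermediate
10 | [(1R,2S)-2-acetoxy-5-bromo-1-(triethylsilyloxy)cyclohex-3-en-1-yl]methyl benzoate, both C5 epimers (not isolated) | O=C(OC[C@]1(O[Si](CC)(CC)CC)CC(Br)C=C[C@@H]1OC(C)=O)c1ccccc1 | intermediate
11 | [(1R,6R)-6-acetoxy-5-bromo-1-(triethylsilyloxy)cyclohex-3-en-1-yl]methyl benzoate, both epimers at the bromine-bearing carbon (not isolated) | O=C(OC[C@]1(O[Si](CC)(CC)CC)CC=CC(Br)[C@@H]1OC(C)=O)c1ccccc1 | intermediate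
12 | [(1R,6S)-6-acetoxy-1-(triethylsilyloxy)cyclohexa-2,4-dien-1-yl]methyl benzoate | O=C(OC[C@]1(O[Si](CC)(CC)CC)C=CC=C[C@@H]1OC(C)=O)c1ccccc1 | intermediate
13 | [(1R,2S,3R,6R)-2-acetoxy-3-(triethylsilyloxy)-7-oxabicyclo[4.1.0]hept-4-en-3-yl]methyl benzoate | O=C(OC[C@]1(O[Si](CC)(CC)CC)C=C[C@H]2O[C@H]2[C@@H]1OC(C)=O)c1ccccc1 | intermediate
14 | [(1R,4S,5R,6S)-6-acetoxy-4-(benzoyloxy)-5-hydroxy-1-(triethylsilyloxy)cyclohex-2-en-1-yl]methyl benzoate | O=C(OC[C@]1(O[Si](CC)(CC)CC)C=C[C@H](OC(=O)c2ccccc2)[C@@H](O)[C@@H]1OC(C)=O)c1ccccc1 | intermediate
15 | kweichowenol B, [(1R,4S,5S,6S)-4-(benzoyloxy)-1,5,6-trihydroxycyclohex-2-en-1-yl]methyl benzoate | O=C(OC[C@]1(O)C=C[C@H](OC(=O)c2ccccc2)[C@@H](O)[C@@H]1O)c1ccccc1 | target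

## Step count and least certain steps

Total: 9 steps. Longest linear sequence: 9 steps (1 to 15); diene 5 enters at step 3.

**Step 3 (key step).** An open-chain 1-oxygenated diene has not been examined with this catalyst family, and three things may go wrong. Endo preference may erode: with cyclic dienes, α-substituted acroleins place the formyl group exo, and that mode would give the C2-epimeric series. The weakly nucleophilic diene may react slowly at low temperature, leaving time for acyl transfer from the enol acetate to the primary amine of the catalyst. Facial discrimination may be lower for the aromatic ester than for the aliphatic esters usually used. The fallback sets out from 4 and 5 and returns at 6. The partners are combined under a chiral Lewis acid instead of an amine salt: the oxazaborolidinium ion generated from the B-(o-tolyl)oxazaborolidine of (R)-α,α-diphenylprolinol and HNTf2, in CH2Cl2 at −78 °C (or its mirror image, whichever gives 6). Activation by coordination at the formyl oxygen involves no free amine, and cationic oxazaborolidines are established for α-substituted acroleins with acyclic dienes. No new compound arises (F0).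

**Step 4.** Acyl scrambling is the likely failure. The acetyl group may shift from O2 to O7 before the benzoyl group arrives, and the benzoyl group may then wander to O2; both migrations run through cyclic orthoester anions of similar accessibility, and acetyl is intrinsically the more mobile group. The fallback sets out from 6 and returns at 8. Reduction with NaBH4 in MeOH, followed in the same flask by K2CO3, removes both esters and gives (1R,2S)-1-(hydroxymethyl)cyclohex-3-ene-1,2-diol F1. Benzoyl chloride 2 with 2,4,6-collidine in CH2Cl2 at −40 °C then acylates only the primary hydroxyl, giving [(1R,2S)-1,2-dihydroxycyclohex-3-en-1-yl]methyl benzoate F2. Ac2O and pyridine finally acetylate the secondary allylic hydroxyl and leave the tertiary one, giving 8.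

**Step 6.** Hydrogen abstraction at C2 or ionic addition of bromine to the alkene may compete in the radical step. In the base step, the transposed bromide 11 may eliminate toward C2 to an enol-acetate diene, or DBU may substitute instead of eliminating. The fallback sets out from 9, returns at 12 and uses no radical chemistry. mCPBA in CH2Cl2 should give the C3–C4 oxirane trans to the acetate F3. PhSeNa, made from PhSeSePh and NaBH4 in EtOH, opens it at C4, away from the acetoxy-bearing carbon, to the trans C3-hydroxy C4-phenylselenide F4. H2O2 oxidises this to the selenoxide F5, which undergoes syn-elimination toward C5 to the allylic alcohol F6 (O3 on the lower face, C4=C5). Heating F6 with 2,4-dinitrobenzenesulfenyl chloride and Et3N in 1,2-dichloroethane at 80 °C forms the allylic sulfenate F7. It rearranges by a [2,3]-shift to the C5 allylic sulfoxide F8, whose syn-elimination can only run toward C6 and gives 12.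

**Step 7 (and with it step 8).** Epoxidation may occur at C5=C6 or on the acetate face of C3=C4, because the inductive effect of the allylic acetate works against the steric bias. In step 8 the C2 acetate may open the oxirane at C3 from within. The fallback sets out from 12, returns at 14 and replaces both steps. OsO4 (cat.) with N-methylmorpholine N-oxide in acetone/H2O, an oxidant more sensitive to hindrance and reliably anti to an allylic acyloxy group, gives the lower-face C3,C4-cis-diol F9 with C5=C6 retained. A Mitsunobu reaction (PPh3, DIAD, PhCO2H, THF, 0 °C) then displaces the more reactive allylic C4 hydroxyl with inversion and installs the benzoate, giving 14.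

**Step 9.** Methanolysis of the hindered C2 acetate may be slow, giving time for partial loss of a benzoate or an acid-catalysed benzoyl shift from O4 to O3. The fallback sets out from 14, returns at 15 and separates the two deprotections. HF·pyridine in THF removes the silyl ether and gives 2-O-acetylkweichowenol B F10. The acetate is then hydrolysed by immobilised Candida antarctica lipase B in pH 7 phosphate buffer/MTBE, where benzoates are not substrates and no base is present, giving 15.

## Further compounds

F0 | step 3 | none | none
F1 | step 4 | (1R,2S)-1-(hydroxymethyl)cyclohex-3-ene-1,2-diol | OC[C@]1(O)CCC=C[C@@H]1O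
F2 | step 4 | [(1R,2S)-1,2-dihydroxycyclohex-3-en-1-yl]methyl benzoate | O=C(OC[C@]1(O)CCC=C[C@@H]1O)c1ccccc1
F3 | step 6 | C3–C4 oxirane of 9, trans to the C2 acetate | O=C(OC[C@]1(O[Si](CC)(CC)CC)CC[C@H]2O[C@H]2[C@@H]1OC(C)=O)c1ccccc1
F4 | step 6 | trans C3-hydroxy C4-phenylselenide from F3 | O=C(OC[C@]1(O[Si](CC)(CC)CC)CC[C@H]([Se]c2ccccc2)[C@@H](O)[C@@H]1OC(C)=O)c1ccccc1
F5 | step 6 | selenoxide of F4 | O=C(OC[C@]1(O[Si](CC)(CC)CC)CC[C@H]([Se](=O)c2ccccc2)[C@@H](O)[C@@H]1OC(C)=O)c1ccccc1
F6 | step 6 | allylic alcohol, C3 hydroxyl on the lower face, C4=C5 alkene | O=C(OC[C@]1(O[Si](CC)(CC)CC)CC=C[C@@H](O)[C@@H]1OC(C)=O)c1ccccc1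
F7 | step 6 | 2,4-dinitrobenzenesulfenate of F6 | O=C(OC[C@]1(O[Si](CC)(CC)CC)CC=C[C@@H](OSc2ccc([N+](=O)[O-])cc2[N+](=O)[O-])[C@@H]1OC(C)=O)c1ccccc1
F8 | step 6 | C5 allylic 2,4-dinitrophenyl sulfoxide, sulfur on the lower face, C3=C4 alkene | O=C(OC[C@]1(O[Si](CC)(CC)CC)C[C@H](C=C[C@@H]1OC(C)=O)S(=O)c1ccc([N+](=O)[O-])cc1[N+](=O)[O-])c1ccccc1
F9 | step 7 | C3,C4-cis-diol of 12 on the lower face, C5=C6 retained | O=C(OC[C@]1(O[Si](CC)(CC)CC)C=C[C@@H](O)[C@@H](O)[C@@H]1OC(C)=O)c1ccccc1
F10 | step 9 | 2-O-acetylkweichowenol B, [(1R,4S,5R,6S)-6-acetoxy-4-(benzoyloxy)-1,5-dihydroxycyclohex-2-en-1-yl]methyl benzoate | O=C(OC[C@]1(O)C=C[C@H](OC(=O)c2ccccc2)[C@@H](O)[C@@H]1OC(C)=O)c1ccccc1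
A1 | alternative 1 | benzoic acid | O=C(O)c1ccccc1
A2 | alternative 1 | (1S,2R)-1,2-dihydroxycyclohexa-3,5-diene-1-carboxylic acid | OC(=O)[C@]1(O)C=CC=C[C@H]1O
A3 | alternative 2 | (1-hydroxy-4-oxocyclohexa-2,5-dien-1-yl)methyl benzoate | O=C(OCC1(O)C=CC(=O)C=C1)c1ccccc1
A4 | alternative 2 | C2–C3 epoxide of A3, syn to the C1 hydroxyl | O=C(OC[C@]1(O)C=CC(=O)[C@H]2O[C@@H]12)c1ccccc1
A5 | alternative 3 | furan-3-ylmethyl benzoate | O=C(OCc1ccoc1)c1ccccc1
A6 | alternative 3 | 2-bromoprop-2-enal | C=C(Br)C=O
A7 | alternative 3 | exo-formyl 2-bromo-7-oxabicyclo[2.2.1]hept-5-ene-2-carbaldehyde with the benzoyloxymethyl group on the alkene carbon next to the CH2-side bridgehead | O=C(OCC1=C[C@@H]2O[C@H]1C[C@@]2(Br)C=O)c1ccccc1
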